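**Plan**
- Retrosynthesis: the three benzyl ethers are cut first, then the O–CH3 bonds at O8 and O5', then the aryl C8–O and C5'–O bonds, and last the 3-O-methyl and 7,4'-O-benzyl bonds, which leads back to morin.
- Enabling feature: the methoxy-bearing C8 of ring A lies para to the C5 hydroxyl and the methoxy-bearing C5' of ring B lies para to the C2' hydroxyl, so both oxygens can be delivered by phenolate-directed para oxygenation.
- Forward, first half: no ring is built and the flavone skeleton of morin is carried through; morin is peracetylated, the 7- and 4'-acetates are exchanged for benzyl, the other acetates are removed and O3 is methylated.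
- Forward, second half: both C–H bonds are oxidised in one persulfate operation that delivers the new oxygens as sulfates; O2' is benzylated at that stage, the sulfates are hydrolysed, the freed phenols are methylated and all benzyl groups are removed by hydrogenolysis.
- Stereochemistry: the target has no stereocenter, so none has to be set.

Key step: step 5

Assumption: the morin hydroxyls are taken to follow the alkylation order usual for flavonols, 7 > 4' > 3 > 2' > 5, the 2'-hydroxyl being slowed by its hydrogen bond and by the twist of ring B.

**Route**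

Step 1
Reactants: 1 morin; 2 acetic anhydride
Product: 3 morin pentaacetate (3,5,7,2',4'-penta-O-acetylmorin)
Conditions: Ac2O, pyridine, DMAP (cat.), 60 °C
Reagents that add atoms: acetic anhydride, CC(=O)OC(C)=O
Why: Exhaustive O-acetylation (nucleophilic acyl substitution with DMAP catalysis) should esterify all five hydroxyls, the chelated 5-OH included, and turns O7 and O4' into the most labile aryl esters of the molecule.

Step 2
Reactants: 3 morin pentaacetate; 4 benzyl bromide
Product: 5 3,5,2'-tri-O-acetyl-7,4'-di-O-benzylmorin
Conditions: BnBr (2.2 equiv), K2CO3, KI (cat.), acetone (undried), reflux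
Reagents that add atoms: benzyl bromide, BrCc1ccccc1
Why: This is the acetate-to-ether exchange known for flavonol peracetates: the 7- and 4'-acetates, conjugated through the rings to the C4 carbonyl, are the first to be cleaved by carbonate, and each phenoxide released should be trapped at once by Williamson etherification while the 3-, 5- and 2'-acetates stay in place.

Step 3
Reactants: 5 3,5,2'-tri-O-acetyl-7,4'-di-O-benzylmorin
Product: 6 7,4'-di-O-benzylmorin (7,4'-bis(benzyloxy)-3,5,2'-trihydroxyflavone)
Conditions: HCl (1.25 M in MeOH), THF, 50 °C
Reagents that add atoms: none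
Why: Acid-catalysed transesterification (methanolysis) should remove the three remaining acetates as methyl acetate without touching the benzyl ethers and without exposing the free flavonol to base and air.

Step 4
Reactants: 6 7,4'-di-O-benzylmorin; 7 iodomethane
Product: 8 7,4'-bis(benzyloxy)-5,2'-dihydroxy-3-methoxyflavone
Conditions: MeI (1.05 equiv), K2CO3 (1.1 equiv), acetone, 25–40 °C
Reagents that add atoms: iodomethane, CI
Why: Williamson O-methylation with one equivalent of base should take the enolic 3-OH, the next hydroxyl of a flavonol to be alkylated after 7-OH and 4'-OH, because the 5-OH is locked in a chelate with the C4 carbonyl and the 2'-OH on the twisted ring B is hydrogen-bonded and shielded.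

Step 5
Reactants: 8 7,4'-bis(benzyloxy)-5,2'-dihydroxy-3-methoxyflavone; 9 potassium persulfate (K2S2O8)
Product: 10 dipotassium 7,4'-bis(benzyloxy)-5,2'-dihydroxy-3-methoxyflavone-8,5'-diyl bis(sulfate)
Conditions: K2S2O8 (3 equiv, in portions), 2 M aq. KOH, pyridine, 10–15 °C, argon; then AcOH to pH 7, unchanged 8 washed out with EtOAc, salt taken up in n-BuOH
Reagents that add atoms: potassium persulfate, [K+].[K+].[O-]S(=O)(=O)OOS(=O)(=O)[O-]
Why: Aqueous KOH ionizes both the 5- and the 2'-hydroxyl, and the carbon para to each phenolate oxygen (C8 on ring A, C5' on ring B) displaces sulfate from the O–O bond of peroxydisulfate; the resulting 4-sulfonatooxycyclohexa-2,5-dienone regains aromaticity by proton shift and leaves an aryl sulfate. The closest known reaction type is the Elbs persulfate oxidation, which converts 5-hydroxy-7-alkoxyflavones into 5,8-dihydroxyflavones and 2-hydroxy-4-alkoxyaryl ketones into their 2,5-dihydroxy congeners; here it is applied to two phenols of one substrate. No ring is closed and no stereocenter is formed; the two bonds made are C8–O and C5'–O. The selectivity required is para rather than ortho substitution at each phenol and no oxidation elsewhere: the Elbs reaction favours the para carbon by itself, the ortho carbons C6 and C3' are each wedged between two oxygen-bearing carbons, and with O7 and O4' benzylated no other phenolate can enter the reaction. Each sulfate lowers the electron density of its ring, which should guard the product against further oxidation, and it marks the new oxygens as anionic esters distinct from the two original hydroxyls.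

Step 6
Reactants: 10 dipotassium 7,4'-bis(benzyloxy)-5,2'-dihydroxy-3-methoxyflavone-8,5'-diyl bis(sulfate); 4 benzyl bromide
Product: 11 dipotassium 7,2',4'-tris(benzyloxy)-5-hydroxy-3-methoxyflavone-8,5'-diyl bis(sulfate)
Conditions: BnBr (1.3 equiv), K2CO3, 18-crown-6 (cat.), DMF, 40 °C
Reagents that add atoms: benzyl bromide, BrCc1ccccc1
Why: Williamson etherification at the sulfate stage should cap the 2'-phenol, the only unchelated hydroxyl left, because the sulfate monoanions are too weakly nucleophilic to be benzylated and the chelated 5-OH stays free, the classical device of alkylating an Elbs sulfate before its hydrolysis.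

Step 7
Reactants: 11 dipotassium 7,2',4'-tris(benzyloxy)-5-hydroxy-3-methoxyflavone-8,5'-diyl bis(sulfate)
Product: 12 7,2',4'-tris(benzyloxy)-5,8,5'-trihydroxy-3-methoxyflavone
Conditions: 2 M HCl, 1,4-dioxane–H2O, 80 °C, argon
Reagents that add atoms: none
Why: Acid-catalysed hydrolysis of the aryl sulfate monoesters (S–O cleavage), the usual second stage of an Elbs oxidation, should free the 8- and 5'-hydroxyls while the benzyl ethers tolerate warm dilute acid and argon guards the 5,8-hydroquinone against autoxidation.

Step 8
Reactants: 12 7,2',4'-tris(benzyloxy)-5,8,5'-trihydroxy-3-methoxyflavone; 7 iodomethane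
Product: 13 7,2',4'-tris(benzyloxy)-5-hydroxy-3,8,5'-trimethoxyflavone
Conditions: MeI (2.2 equiv), K2CO3, acetone, 45 °C, argon
Reagents that add atoms: iodomethane, CI
Why: Williamson O-methylation should take the 8- and 5'-hydroxyls, which are ordinary phenols, and spare the 5-OH chelated to the C4 carbonyl, as in the partial methylation of 5,8-dihydroxyflavones to 5-hydroxy-8-methoxyflavones.

Step 9
Reactants: 13 7,2',4'-tris(benzyloxy)-5-hydroxy-3,8,5'-trimethoxyflavone
Product: 14 5,7,2',4'-tetrahydroxy-3,8,5'-trimethoxyflavone
Conditions: H2 (1 atm), Pd/C (10%), EtOAc–MeOH, 25 °C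
Reagents that add atoms: none
Why: Catalytic hydrogenolysis over Pd/C should cleave the three benzyl ethers to the 7-, 2'- and 4'-hydroxyls, while the methyl ethers and the tetrasubstituted C2=C3 bond of the flavone are not reduced under these conditions.

**Compound list**

1 | morin (3,5,7,2',4'-pentahydroxyflavone) | O=c1c(O)c(-c2ccc(O)cc2O)oc2cc(O)cc(O)c12 | starting material
2 | acetic anhydride | CC(=O)OC(C)=O | starting material
3 | morin pentaacetate (3,5,7,2',4'-penta-O-acetylmorin) | CC(=O)Oc1ccc(-c2oc3cc(OC(C)=O)cc(OC(C)=O)c3c(=O)c2OC(C)=O)c(OC(C)=O)c1 | intermediate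
4 | benzyl bromide | BrCc1ccccc1 | starting material
5 | 3,5,2'-tri-O-acetyl-7,4'-di-O-benzylmorin | CC(=O)Oc1cc(OCc2ccccc2)ccc1-c1oc2cc(OCc3ccccc3)cc(OC(C)=O)c2c(=O)c1OC(C)=O | intermediate
6 | 7,4'-di-O-benzylmorin (7,4'-bis(benzyloxy)-3,5,2'-trihydroxyflavone) | O=c1c(O)c(-c2ccc(OCc3ccccc3)cc2O)oc2cc(OCc3ccccc3)cc(O)c12 | intermediate
7 | iodomethane | CI | starting material
8 | 7,4'-bis(benzyloxy)-5,2'-dihydroxy-3-methoxyflavone | COc1c(-c2ccc(OCc3ccccc3)cc2O)oc2cc(OCc3ccccc3)cc(O)c2c1=O | intermediate
9 | potassium persulfate (K2S2O8) | [K+].[K+].[O-]S(=O)(=O)OOS(=O)(=O)[O-] | starting material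
10 | dipotassium 7,4'-bis(benzyloxy)-5,2'-dihydroxy-3-methoxyflavone-8,5'-diyl bis(sulfate) | COc1c(-c2cc(OS(=O)(=O)[O-])c(OCc3ccccc3)cc2O)oc2c(OS(=O)(=O)[O-])c(OCc3ccccc3)cc(O)c2c1=O.[K+].[K+] | intermediate
11 | dipotassium 7,2',4'-tris(benzyloxy)-5-hydroxy-3-methoxyflavone-8,5'-diyl bis(sulfate) | COc1c(-c2cc(OS(=O)(=O)[O-])c(OCc3ccccc3)cc2OCc2ccccc2)oc2c(OS(=O)(=O)[O-])c(OCc3ccccc3)cc(O)c2c1=O.[K+].[K+] | intermediate
12 | 7,2',4'-tris(benzyloxy)-5,8,5'-trihydroxy-3-methoxyflavone | COc1c(-c2cc(O)c(OCc3ccccc3)cc2OCc2ccccc2)oc2c(O)c(OCc3ccccc3)cc(O)c2c1=O | intermediate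
13 | 7,2',4'-tris(benzyloxy)-5-hydroxy-3,8,5'-trimethoxyflavone | COc1cc(-c2oc3c(OC)c(OCc4ccccc4)cc(O)c3c(=O)c2OC)c(OCc2ccccc2)cc1OCc1ccccc1 | intermediate
14 | 5,7,2',4'-tetrahydroxy-3,8,5'-trimethoxyflavone | COc1cc(-c2oc3c(OC)c(O)cc(O)c3c(=O)c2OC)c(O)cc1O | target

**Step count and risks**

Total step count: 9. Longest linear sequence: 9 steps, from morin 1 to 14.

Steps most likely to fail:

1. Step 5 (twofold Elbs oxidation). The second oxidation may stall at the monosulfate stage. The electron-rich rings may be degraded oxidatively in alkali. The pyrone ring of the 2'-hydroxyflavone may open in base. Fallback: the two C–O bonds are made in separate operations on substrates that each offer a single phenolate. It sets out from 8. K2S2O8 in K2CO3/KHCO3 buffer near pH 10 (aqueous pyridine) should ionize the 2'-hydroxyl but largely not the chelated 5-hydroxyl, and so oxidize ring B alone to potassium 7,4'-bis(benzyloxy)-5,2'-dihydroxy-3-methoxyflavon-5'-yl sulfate F1. Benzylation of the 2'-hydroxyl (BnBr, K2CO3, DMF) should then give potassium 7,2',4'-tris(benzyloxy)-5-hydroxy-3-methoxyflavon-5'-yl sulfate F2. A second Elbs oxidation in aqueous KOH and pyridine, now the well-precedented case of a 5-hydroxy-7-benzyloxyflavone with one free phenol, should install the C8 sulfate. The route is rejoined at 11.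

2. Step 4 (3-O-methylation). Site selectivity between the 3- and the 2'-hydroxyl may be lost, with methylation at O2' or at both oxygens. Fallback: control is moved from phenol acidity to acyl lability. It sets out from 5. Prolonged treatment with MeI and K2CO3 in refluxing acetone should exchange the 3-acetate, an enol ester and the next most labile acyl group, for methyl. This gives 5,2'-di-O-acetyl-7,4'-di-O-benzyl-3-O-methylmorin F3. Methanolic HCl then removes the two remaining acetates, and the route is rejoined at 8.

3. Step 2 (acetate-to-benzyl exchange). Acetate cleavage may be unselective, or acetyl groups may migrate between O3 and O2', so that benzyl is delivered to the wrong oxygens. Fallback: the acetates are dispensed with and the hydroxyls are differentiated by acidity. It sets out from 1. Direct benzylation of unprotected morin with BnBr (2 equiv) and KHCO3 in DMF at 40 °C should alkylate the two most acidic hydroxyls, 7-OH and 4'-OH, first. After chromatographic removal of products benzylated at O3, the route is rejoined at 6. This detour makes no compound outside the list (F0).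

Further compounds
F1 | step 5 | potassium 7,4'-bis(benzyloxy)-5,2'-dihydroxy-3-methoxyflavon-5'-yl sulfate | COc1c(-c2cc(OS(=O)(=O)[O-])c(OCc3ccccc3)cc2O)oc2cc(OCc3ccccc3)cc(O)c2c1=O.[K+]
F2 | step 5 | potassium 7,2',4'-tris(benzyloxy)-5-hydroxy-3-methoxyflavon-5'-yl sulfate | COc1c(-c2cc(OS(=O)(=O)[O-])c(OCc3ccccc3)cc2OCc2ccccc2)oc2cc(OCc3ccccc3)cc(O)c2c1=O.[K+]
F3 | step 4 | 5,2'-di-O-acetyl-7,4'-di-O-benzyl-3-O-methylmorin | COc1c(-c2ccc(OCc3ccccc3)cc2OC(C)=O)oc2cc(OCc3ccccc3)cc(OC(C)=O)c2c1=O
F0 | step 2 | none | none
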